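# Proposed total synthesis of CNP0230988.9 (compound 35) by dichloroketene ring expansion of a cyclooctadienone

## The problem

Compound 35 is a germacranolide: a ten-membered carbocycle (C1–C10) with a trans-fused α-methylene-γ-butyrolactone across C6–C7 (C11–C13), an (S)-2-methylbutanoate on the C8 oxygen, an acetoxymethyl group (C15) on C4 and a formyl group (C14) on C10. Both trisubstituted ring alkenes, C1=C10 and C4=C5, have their two ring bonds cis (E by the CIP rules, because C14 and C15 outrank the ring carbons). This geometry is hard to secure in an open chain or in a direct ten-membered ring closure. The three contiguous stereocentres C6, C7 and C8 (all R) sit on a flexible ring, with C6–O trans and C8–O cis to the C7–C11 bond. C6 can be set by a chiral catalyst, C7 relative to C6 while it is still epimerisable between two carbonyl groups, and C8 relative to C7 by the approach of a hydride. The fourth stereocentre comes with (S)-2-methylbutanoic acid and must never meet an enolising base. The α-methylene lactone and the C14 enal are Michael acceptors, the acetate and the C8 ester are base-labile, and the lactone oxygen on C6 is allylic, so these groups must appear late and in a fixed order. The feature that opens the route is that removal of C7 and C8 leaves a cis,cis-cycloocta-1,5-diene in which C6 is bonded to C9. An eight-membered ring holds only cis alkenes, and the oxygens on C6 and C8 are 1,3-related, so the ten-membered ring is the 1,3-dione formed by inserting a two-carbon ketene unit into the C6–C9 bond of a cyclooctadienone.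

## Retrosynthesis

**35 ⇒ 34 ⇒ 33 ⇒ 31 + 32 ⇒ 30.** The last cuts are at heteroatom bonds. The C14 aldehyde goes back through alcohol 34 to PMB ether 33, the C8 ester to hydroxy lactone 31 and acid 32, and the C15 acetate to diol 30. The esters are attached late because the stereocentre of 32 and the acetate would not survive the enolate chemistry that introduces C13. The aldehyde comes last because a free C8 hydroxyl would close a lactol onto it. The forward steps must distinguish a primary allylic hydroxyl (C15) from a hindered secondary one (C8) and must oxidise C14 beside two Michael acceptors.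

**30 ⇒ 29 ⇒ 26.** The exocyclic C11=C13 bond is cut next, with O8 held as a silyl ether (29 from 26). Adding C13 to a finished lactone by aminomethylation and elimination is preferred to bringing a three-carbon acrylate unit to C7, which enolate alkylation cannot attach through its α-carbon. Lactone 26 lacks the most reactive electrophile of the target. The forward step needs C11 to be the only enolisable carbon.

**26 ⇒ 25 ⇒ 24 ⇒ 22.** The C8–H bond is cut (25 from ketone 24), then the lactone C–O bond and the C6–H bond (24 from keto ester 22). Reducing C6 first and closing the lactone before C8 is reduced removes any choice between two hydroxyl groups; the C8 hydroxyl, being cis to the arm, would otherwise compete. Compound 22 is a racemic β-diketone with one labile stereocentre. The catalyst must select the conjugated carbonyl and its face, C7 must follow by dynamic resolution, and the hydride must reach C8 anti to C11.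

**22 ⇒ 20 + 21.** The C7–C11 bond is cut to give dione 20 and methyl bromoacetate 21. C7 is the only doubly activated carbon of 20, so the two-carbon arm goes on without any regiochemical question. Dione 20 is achiral.

**20 ⇒ 19 ⇒ 18 ⇒ 15 + 17 (from 16).** This is the key disconnection. Joining C6 to C9 in 20 gives the cis-fused cyclobutanone 19 and its dichloro precursor 18, the [2+2] adduct of trienol ether 15 and dichloroketene 17 (from acid chloride 16). Compared with a direct ten-membered closure, both ring alkenes are carried by an eight-membered ring where they can only be cis, and the two carbonyl groups arrive 1,3-related. The forward reaction must add the ketene to the enol ether only, with its carbonyl carbon at C9. The later retro-aldol must break C6–C9 and not C6–C7.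

**15 ⇒ 14 ⇒ 13 ⇒ 12.** The enol ether 15 comes from dienone 14 and this from dienol 13. The C1=C10 bond of 13 is cut by ring-closing metathesis to trienol 12. Closing at the alcohol stage keeps C1=C10 from drifting into conjugation. The C4=C5 alkene, already in place, holds the two reacting arms cis. The forward step must form a trisubstituted alkene in an eight-membered ring.

**12 ⇒ 7 + 10.** The C6–C9 bond is cut to enal 7 and allylic bromide 10. The allyl unit of 10 is symmetrical, so the Barbier addition has no regiochemical issue, and the carbinol stereocentre is removed by oxidation.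

**7 ⇒ 6 ⇒ 4 + 5; 4 ⇒ 2 ⇒ 1; 10 ⇒ 9 ⇒ 8.** The C3–C4 bond of dienol 6 is cut to (Z)-iodide 4 and organozinc reagent 5. Hydroxyl-directed hydroalumination and iodination of alkynol 2 (from diol 1) fixes the alkene geometry. Olefination chemistry would give alkene mixtures when the two groups on C4 are of similar size. Bromide 10 comes from diol 8 through ether 9.

## Roads not taken

**Alternative 1:** The cut is C5–C6, made in the open chain with both esters already in place. CrCl2 with catalytic NiCl2 would join the vinyl iodide carbon of aldehyde A1 to its formyl carbon and give the ten-membered allylic alcohol A2.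
- Merits: the route is convergent, C7 and C8 are set by open-chain asymmetric chemistry before the ring exists, and the endgame is short. In absolute stereocontrol at C7 and C8 this road is better than the chosen plan.
- Weak points: both trisubstituted alkenes must be made with full geometric control in the chain. The ten-membered closure works against strain and dimerisation. The configuration at C6 is decided in the macrocyclisation without a reliable model. A1 is a β-acyloxy aldehyde whose α-hydrogen is also allylic, so loss of the 2-methylbutanoate and epimerisation at C7 threaten.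
- Comparison: the chosen plan sets against it ring alkenes that cannot be formed with the wrong geometry, no macrocyclisation, and achiral or racemic intermediates up to step 13.

**Alternative 2:** The cut is the C1=C10 alkene, traced back to a C6–C10 bond of a fused five–seven ring system. The alkoxide of the cis-fused mesylate A3 would fragment (Wharton/Grob) to the cyclodecadienone A4.
- Merits: the alkene geometry follows stereospecifically from the relative configuration at C1 and C10. C7 and C8 are set on a cyclopentane. The C8 oxygen is already an ether when C6 is a ketone, so the carbonyl-differentiation problem of the chosen plan does not arise. In these respects it is the better road.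
- Weak points: A3 needs three further stereocentres (C1, C6 and the quaternary C10) in one defined relationship, an antiperiplanar alignment in a seven-membered ring, and an enantioselective entry. Its preparation would be much longer than the whole front end of the chosen plan, and C6 must still be reduced late.
- Comparison: the chosen plan sets against it the construction of a stereocentre-free ring and a catalyst-controlled reduction that selects the conjugated carbonyl.

**Alternative 3:** The cut is a cyclobutane across C1–C10 and C4–C5. Irradiation of cyclohexenone A5 with cyclobutene ester A6 would give the tricyclic photoadduct A7, and thermal cycloreversion of the central four-membered ring would open the ten-membered diene.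
- Merits: two carbon–carbon bonds and the whole ring perimeter come from one photochemical step, and C7 and C8 are set on a six-membered ring. On paper this is the shortest way to the skeleton.
- Weak points: the cycloreversion is not allowed as a concerted thermal process. It needs high temperature and a diradical path, which favours ring-trans alkene geometry and Cope rearrangement over the cis,cis-diene. The silyloxy ketone and the esters would suffer under these conditions. Regio- and face selectivity of the photoaddition are open. C15 enters as an ester that must later be reduced beside other carbonyl groups.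
- Comparison: the chosen plan sets against it guaranteed alkene geometry and no step above 50 °C.

Key step: step 11

Remark: germacrane numbering is used throughout (ring C1–C10, lactone C11–C13, C14 on C10, C15 on C4); alkoxides and enolates formed by simple deprotonation are treated as forms of the compound named.

## Route

Step 1
Reactants: 1 but-2-yne-1,4-diol
Product: 2 4-[(tert-butyldiphenylsilyl)oxy]but-2-yn-1-ol
Conditions: NaH (1 equiv), THF, 0 °C; TBDPSCl (1 equiv); 1 in threefold excess
Reagents that add atoms: tert-butyl(chloro)diphenylsilane, CC(C)(C)[Si](Cl)(c1ccccc1)c1ccccc1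
Why: Monosilylation of a symmetrical diol through its monoalkoxide; the excess of the cheap diol suppresses the bis-ether.

Step 2
Reactants: 2 4-[(tert-butyldiphenylsilyl)oxy]but-2-yn-1-ol
Product: 4 (Z)-4-[(tert-butyldiphenylsilyl)oxy]-3-iodobut-2-en-1-ol, via cyclic sodium alkenylalanate 3 (not isolated)
Conditions: NaAlH2(OCH2CH2OMe)2, THF, 0 °C; then I2, THF, −78 °C
Reagents that add atoms: iodine, II
Why: Hydroxyl-directed trans-hydroalumination of a propargylic alcohol (hydride to the carbon next to CH2OH, aluminium to the distal carbon in a five-membered alanate), then iodinolysis with retention. Iodine ends cis to CH2OH, which later places C3 cis to C6.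

Step 3
Reactants: 4 (Z)-4-[(tert-butyldiphenylsilyl)oxy]-3-iodobut-2-en-1-ol; 5 but-3-enylzinc bromide
Product: 6 (E)-3-{[(tert-butyldiphenylsilyl)oxy]methyl}hepta-2,6-dien-1-ol
Conditions: PdCl2(dppf) (5 mol %), THF, 25 to 45 °C; 5 in excess
Reagents that add atoms: none
Why: Negishi sp2–sp3 coupling; oxidative addition of the C–I bond to zerovalent palladium and reductive elimination both go with retention, so the butenyl chain (C1–C3) replaces iodine cis to the CH2OH carbon (C6). The free hydroxyl is tolerated by the excess organozinc reagent.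

Step 4
Reactants: 6 (E)-3-{[(tert-butyldiphenylsilyl)oxy]methyl}hepta-2,6-dien-1-ol
Product: 7 (E)-3-{[(tert-butyldiphenylsilyl)oxy]methyl}hepta-2,6-dienal
Conditions: MnO2, CH2Cl2, 25 °C
Reagents that add atoms: none
Why: Allylic alcohol oxidation on MnO2 under neutral conditions, which should leave the alkene geometry and the silyl ether untouched.

Step 5
Reactants: 8 2-methylenepropane-1,3-diol
Product: 9 2-{[(4-methoxybenzyl)oxy]methyl}prop-2-en-1-ol
Conditions: NaH (1 equiv), THF/DMF, 0 °C; PMBCl, Bu4NI (cat.); 8 in excess
Reagents that add atoms: 4-methoxybenzyl chloride, COc1ccc(CCl)cc1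
Why: Williamson monoetherification of a symmetrical diol.

Step 6
Reactants: 9 2-{[(4-methoxybenzyl)oxy]methyl}prop-2-en-1-ol
Product: 10 1-({[2-(bromomethyl)prop-2-en-1-yl]oxy}methyl)-4-methoxybenzene
Conditions: CBr4, PPh3, CH2Cl2, 0 °C
Reagents that add atoms: tetrabromomethane, BrC(Br)(Br)Br
Why: Appel bromination of a primary allylic alcohol under neutral conditions; the PMB ether is not affected.

Step 7
Reactants: 7 (E)-3-{[(tert-butyldiphenylsilyl)oxy]methyl}hepta-2,6-dienal; 10 1-({[2-(bromomethyl)prop-2-en-1-yl]oxy}methyl)-4-methoxybenzene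
Product: 12 rac-(E)-6-{[(tert-butyldiphenylsilyl)oxy]methyl}-2-{[(4-methoxybenzyl)oxy]methyl}deca-1,5,9-trien-4-ol, via allylzinc bromide 11 (not isolated)
Conditions: Zn dust, THF/sat. aq NH4Cl, 0 to 25 °C
Reagents that add atoms: none
Why: Zinc-mediated Barbier allylation; the allylzinc species adds 1,2 to the enal through a six-membered transition state and forms the C6–C9 bond. The carbinol stereocentre (C6) is racemic and is removed in step 9.

Step 8
Reactants: 12 rac-(E)-6-{[(tert-butyldiphenylsilyl)oxy]methyl}-2-{[(4-methoxybenzyl)oxy]methyl}deca-1,5,9-trien-4-ol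
Product: 13 rac-(2E,6E)-3-{[(tert-butyldiphenylsilyl)oxy]methyl}-7-{[(4-methoxybenzyl)oxy]methyl}cycloocta-2,6-dien-1-ol (both ring alkenes cis in the ring)
Conditions: second-generation Grubbs catalyst RuCl2(=CHPh)(H2IMes)(PCy3) (5–10 mol %), CH2Cl2 (0.002 M), 40 °C, argon sweep
Reagents that add atoms: none
Why: Ring-closing metathesis of the terminal alkene onto the 1,1-disubstituted alkene forms the trisubstituted C1=C10 bond, which can only be cis in an eight-membered ring. The C4=C5 alkene holds the two arms cis, and high dilution with removal of ethene offsets the ring strain.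

Step 9
Reactants: 13 rac-(2E,6E)-3-{[(tert-butyldiphenylsilyl)oxy]methyl}-7-{[(4-methoxybenzyl)oxy]methyl}cycloocta-2,6-dien-1-ol
Product: 14 (2E,6E)-3-{[(tert-butyldiphenylsilyl)oxy]methyl}-7-{[(4-methoxybenzyl)oxy]methyl}cycloocta-2,6-dien-1-one
Conditions: Dess–Martin periodinane, NaHCO3, CH2Cl2, 0 °C
Reagents that add atoms: none
Why: Periodinane oxidation of the allylic alcohol; the buffered, non-enolising medium should keep C1=C10 in its β,γ-position to the new ketone.

Step 10
Reactants: 14 (2E,6E)-3-{[(tert-butyldiphenylsilyl)oxy]methyl}-7-{[(4-methoxybenzyl)oxy]methyl}cycloocta-2,6-dien-1-one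
Product: 15 1-{[(tert-butyldiphenylsilyl)oxy]methyl}-5-{[(4-methoxybenzyl)oxy]methyl}-3-[(trimethylsilyl)oxy]cycloocta-1,3,5-triene (all ring alkenes cis; enol ether at C6=C9)
Conditions: LiN(iPr)2, THF, −78 °C; then Me3SiCl/Et3N, −78 to 0 °C; non-aqueous work-up, used at once
Reagents that add atoms: chlorotrimethylsilane, C[Si](C)(C)Cl
Why: Kinetic deprotonation of the enone at C9, its only sp3 α-carbon and further activated by C1=C10, then O-silylation of the dienolate. The tub-shaped triene is kept cold to avoid hydrolysis and 6π-electrocyclisation.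

Step 11
Reactants: 15 1-{[(tert-butyldiphenylsilyl)oxy]methyl}-5-{[(4-methoxybenzyl)oxy]methyl}-3-[(trimethylsilyl)oxy]cycloocta-1,3,5-triene; 16 dichloroacetyl chloride
Product: 18 rac-(1R*,8R*)-10,10-dichloro-3-{[(tert-butyldiphenylsilyl)oxy]methyl}-7-{[(4-methoxybenzyl)oxy]methyl}-1-[(trimethylsilyl)oxy]bicyclo[6.2.0]deca-2,6-dien-9-one (cis-fused), via dichloroketene 17 (not isolated)
Conditions: Et3N (1.5 equiv), 16 (1.3 equiv) added over 4 h, hexane, 0 to 20 °C
Reagents that add atoms: none
Why: Et3N dehydrochlorinates 16 to dichloroketene 17, whose carbonyl carbon (the future C8) is attacked by C9, the nucleophilic β-carbon of the silyl enol ether; the dichloro-enolate carbon (the future C7) then bonds to the silyloxy-stabilised cationic C6, an asynchronous, near-stepwise [2+2] cycloaddition. The closest known reaction type is the dichloroketene cycloaddition to trimethylsilyl enol ethers of cycloalkanones, the first stage of their two-carbon ring expansion to cycloalkane-1,3-diones. The cyclobutanone closes by 4-exo-trig attack of the enolate carbon on the oxocarbenium carbon, and because both bonds form on the same face of the ring alkene the fusion to the eight-membered ring can only be cis. The two new stereocentres C6 and C9 are thus fixed relative to each other by this suprafacial addition; the substrate is achiral, 18 is racemic, and both centres are erased in step 12. The step needs site selectivity for C6=C9 over C4=C5 and C1=C10 and the orientation C8 to C9: the silyloxy group makes C9 the most electron-rich carbon and puts the positive charge on C6, where C4=C5 adds allylic stabilisation. The competitor is the vinylogous terminus C1; the tub shape of the cycloocta-1,3,5-triene twists C10=C1 out of conjugation with the enol ether, and closure after attack at C1 would have to create a quaternary C10 next to the CCl2 group. A non-polar solvent, slow generation of the ketene and temperatures at or below 20 °C should hold back ketene oligomerisation and electrocyclisation of the triene.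

Step 12
Reactants: 18 rac-(1R*,8R*)-10,10-dichloro-3-{[(tert-butyldiphenylsilyl)oxy]methyl}-7-{[(4-methoxybenzyl)oxy]methyl}-1-[(trimethylsilyl)oxy]bicyclo[6.2.0]deca-2,6-dien-9-one
Product: 20 (4E,8E)-5-{[(tert-butyldiphenylsilyl)oxy]methyl}-9-{[(4-methoxybenzyl)oxy]methyl}cyclodeca-4,8-diene-1,3-dione (carbonyl groups at C6 and C8), via dechlorinated cyclobutanone 19 (not isolated)
Conditions: Zn dust, AcOH, i-PrOH/H2O, 0 to 25 °C
Reagents that add atoms: none
Why: Zinc reduces the α,α-dichloroketone; the acidic aqueous medium then removes the silyl group and the β-hydroxycyclobutanone opens by retro-aldol cleavage of C6–C9, driven by ring strain (the known second stage of the ketene ring expansion). Cleavage at C9 is favoured over C6–C7 because the C9 carbanion is an allyl-stabilised enolate, and the protic medium protonates it at C9 before alkene migration or transannular addition.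

Step 13
Reactants: 20 (4E,8E)-5-{[(tert-butyldiphenylsilyl)oxy]methyl}-9-{[(4-methoxybenzyl)oxy]methyl}cyclodeca-4,8-diene-1,3-dione; 21 methyl bromoacetate
Product: 22 methyl rac-2-[(3E,7E)-4-{[(tert-butyldiphenylsilyl)oxy]methyl}-8-{[(4-methoxybenzyl)oxy]methyl}-2,10-dioxocyclodeca-3,7-dien-1-yl]acetate (arm on C7)
Conditions: K2CO3, acetone, 25 °C
Reagents that add atoms: none
Why: C-alkylation of the β-diketone at C7, its only doubly activated carbon, with a reactive α-halo ester. The new stereocentre is racemic and stays epimerisable, as the next step requires.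

Step 14
Reactants: 22 methyl rac-2-[(3E,7E)-4-{[(tert-butyldiphenylsilyl)oxy]methyl}-8-{[(4-methoxybenzyl)oxy]methyl}-2,10-dioxocyclodeca-3,7-dien-1-yl]acetate
Product: 24 (1(10)E,4E,6R,7S)-15-[(tert-butyldiphenylsilyl)oxy]-14-[(4-methoxybenzyl)oxy]-8-oxogermacra-1(10),4-dien-12,6-olide (trans-fused lactone), via hydroxy keto ester 23 (not isolated)
Conditions: RuCl[(S,S)-TsDPEN](p-cymene) (2 mol %), HCO2H/Et3N (5:2), CH2Cl2, 25 °C; then PPTS (cat.), toluene, 50 °C
Reagents that add atoms: none
Why: Noyori–Ikariya asymmetric transfer hydrogenation with dynamic kinetic resolution: the catalyst reduces the conjugated C6 carbonyl, with C4=C5 in the role of the aryl group, which defines both the site and the 6R face, while the C7 epimers interconvert through the diketone enol. The faster epimer should give the syn hydroxy ketone 23 (6R,7S; C6–O trans to C7–C11 on the ring), as open-chain α-alkyl β-keto carbonyl compounds do. Mild acid then closes the lactone onto the only hydroxyl group with loss of methanol.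

Step 15
Reactants: 24 (1(10)E,4E,6R,7S)-15-[(tert-butyldiphenylsilyl)oxy]-14-[(4-methoxybenzyl)oxy]-8-oxogermacra-1(10),4-dien-12,6-olide
Product: 25 (1(10)E,4E,6R,7R,8R)-15-[(tert-butyldiphenylsilyl)oxy]-8-hydroxy-14-[(4-methoxybenzyl)oxy]germacra-1(10),4-dien-12,6-olide
Conditions: LiBH(s-Bu)3, THF, −78 °C; AcOH quench at −78 °C
Reagents that add atoms: none
Why: Sterically controlled hydride addition to the C8 ketone from the face of C7–H, anti to the lactone carbon C11 on the neighbouring ring-fusion carbon, should give the alcohol with C8–O cis to C11 (8R). The lactone is inert to this reagent at −78 °C, and the cold acidic quench avoids translactonisation.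

Step 16
Reactants: 25 (1(10)E,4E,6R,7R,8R)-15-[(tert-butyldiphenylsilyl)oxy]-8-hydroxy-14-[(4-methoxybenzyl)oxy]germacra-1(10),4-dien-12,6-olide
Product: 26 (1(10)E,4E,6R,7S,8R)-15-[(tert-butyldiphenylsilyl)oxy]-14-[(4-methoxybenzyl)oxy]-8-[(triethylsilyl)oxy]germacra-1(10),4-dien-12,6-olide
Conditions: Et3SiCl, imidazole, DMF, 0 to 25 °C
Reagents that add atoms: chlorotriethylsilane, CC[Si](Cl)(CC)CC
Why: Silylation of the secondary alcohol, so that no alkoxide sits cis to the lactone during the enolate chemistry that follows.

Step 17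
Reactants: 26 (1(10)E,4E,6R,7S,8R)-15-[(tert-butyldiphenylsilyl)oxy]-14-[(4-methoxybenzyl)oxy]-8-[(triethylsilyl)oxy]germacra-1(10),4-dien-12,6-olide
Product: 29 (1(10)E,4E,6R,7S,8R)-15-[(tert-butyldiphenylsilyl)oxy]-14-[(4-methoxybenzyl)oxy]-8-[(triethylsilyl)oxy]germacra-1(10),4,11(13)-trien-12,6-olide, via Mannich base 27 (not isolated), via ammonium iodide 28 (not isolated)
Conditions: LiN(iPr)2, THF, −78 °C; Me2N=CH2+ I−, −78 to 0 °C; then MeI, MeOH, 25 °C; then aq NaHCO3, CH2Cl2
Reagents that add atoms: N,N-dimethylmethyleneiminium iodide (Eschenmoser's salt), C=[N+](C)C.[I-]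
Why: α-Methylenation of a γ-lactone by enolate aminomethylation with Eschenmoser's salt, quaternisation and E1cB elimination. C11 is the only enolisable carbon in 26.

Step 18
Reactants: 29 (1(10)E,4E,6R,7S,8R)-15-[(tert-butyldiphenylsilyl)oxy]-14-[(4-methoxybenzyl)oxy]-8-[(triethylsilyl)oxy]germacra-1(10),4,11(13)-trien-12,6-olide
Product: 30 (1(10)E,4E,6R,7R,8R)-8,15-dihydroxy-14-[(4-methoxybenzyl)oxy]germacra-1(10),4,11(13)-trien-12,6-olide
Conditions: HF·pyridine, THF/pyridine, 0 to 25 °C
Reagents that add atoms: none
Why: Fluoride cleavage of both silyl ethers, driven by the Si–F bond. The PMB ether, the lactone and the exocyclic alkene should be stable to buffered HF.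

Step 19
Reactants: 30 (1(10)E,4E,6R,7R,8R)-8,15-dihydroxy-14-[(4-methoxybenzyl)oxy]germacra-1(10),4,11(13)-trien-12,6-olide
Product: 31 (1(10)E,4E,6R,7R,8R)-15-acetoxy-8-hydroxy-14-[(4-methoxybenzyl)oxy]germacra-1(10),4,11(13)-trien-12,6-olide
Conditions: AcCl (1.1 equiv), 2,4,6-collidine, CH2Cl2, −78 °C
Reagents that add atoms: acetyl chloride, CC(=O)Cl
Why: Chemoselective acylation of the unhindered primary allylic hydroxyl (C15) beside the secondary hydroxyl at C8, which is flanked by the ring-fusion carbon.

Step 20
Reactants: 31 (1(10)E,4E,6R,7R,8R)-15-acetoxy-8-hydroxy-14-[(4-methoxybenzyl)oxy]germacra-1(10),4,11(13)-trien-12,6-olide; 32 (S)-2-methylbutanoic acid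
Product: 33 (1(10)E,4E,6R,7R,8R)-15-acetoxy-14-[(4-methoxybenzyl)oxy]-8-{[(2S)-2-methylbutanoyl]oxy}germacra-1(10),4,11(13)-trien-12,6-olide
Conditions: DCC, DMAP (0.1 equiv), CH2Cl2, 0 to 25 °C
Reagents that add atoms: none
Why: Steglich esterification of the secondary alcohol. No enolising base is present, so the α-stereocentre of the acid and the methylene lactone should be preserved.

Step 21
Reactants: 33 (1(10)E,4E,6R,7R,8R)-15-acetoxy-14-[(4-methoxybenzyl)oxy]-8-{[(2S)-2-methylbutanoyl]oxy}germacra-1(10),4,11(13)-trien-12,6-olide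
Product: 34 (1(10)E,4E,6R,7R,8R)-15-acetoxy-14-hydroxy-8-{[(2S)-2-methylbutanoyl]oxy}germacra-1(10),4,11(13)-trien-12,6-olide
Conditions: DDQ (1.2 equiv), CH2Cl2/pH 7 buffer, 0 °C
Reagents that add atoms: none
Why: Oxidative cleavage of the PMB ether by hydride abstraction from the electron-rich benzylic position; esters, lactone and alkenes are inert.

Step 22
Reactants: 34 (1(10)E,4E,6R,7R,8R)-15-acetoxy-14-hydroxy-8-{[(2S)-2-methylbutanoyl]oxy}germacra-1(10),4,11(13)-trien-12,6-olide
Product: 35 (1(10)E,4E,6R,7R,8R)-15-acetoxy-8-{[(2S)-2-methylbutanoyl]oxy}-14-oxogermacra-1(10),4,11(13)-trien-12,6-olide (CNP0230988.9)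
Conditions: MnO2, CH2Cl2, 25 °C
Reagents that add atoms: none
Why: Oxidation of the primary allylic alcohol to the enal on MnO2. The neutral conditions should spare the acetate, the ester stereocentre and both Michael acceptors, and no stereocentre is touched.

## Compound list

1 | but-2-yne-1,4-diol | OCC#CCO | starting material
2 | 4-[(tert-butyldiphenylsilyl)oxy]but-2-yn-1-ol | OCC#CCO[Si](c1ccccc1)(c1ccccc1)C(C)(C)C | intermediate
3 | cyclic sodium alkenylalanate from 2 (not isolated) | [Na+].COCCO[Al-]1(OCCOC)OCC=C1CO[Si](c1ccccc1)(c1ccccc1)C(C)(C)C | intermediate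
4 | (Z)-4-[(tert-butyldiphenylsilyl)oxy]-3-iodobut-2-en-1-ol | OC/C=C(\I)CO[Si](c1ccccc1)(c1ccccc1)C(C)(C)C | intermediate
5 | but-3-enylzinc bromide | C=CCC[Zn]Br | starting material
6 | (E)-3-{[(tert-butyldiphenylsilyl)oxy]methyl}hepta-2,6-dien-1-ol | OC/C=C(/CO[Si](c1ccccc1)(c1ccccc1)C(C)(C)C)CCC=C | intermediate
7 | (E)-3-{[(tert-butyldiphenylsilyl)oxy]methyl}hepta-2,6-dienal | O=C/C=C(/CO[Si](c1ccccc1)(c1ccccc1)C(C)(C)C)CCC=C | intermediate
8 | 2-methylenepropane-1,3-diol | C=C(CO)CO | starting material
9 | 2-{[(4-methoxybenzyl)oxy]methyl}prop-2-en-1-ol | C=C(CO)COCc1ccc(OC)cc1 | intermediate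
10 | 1-({[2-(bromomethyl)prop-2-en-1-yl]oxy}methyl)-4-methoxybenzene | C=C(CBr)COCc1ccc(OC)cc1 | intermediate
11 | {2-[(4-methoxybenzyloxy)methyl]allyl}zinc bromide (not isolated) | C=C(C[Zn]Br)COCc1ccc(OC)cc1 | intermediate
12 | rac-(E)-6-{[(tert-butyldiphenylsilyl)oxy]methyl}-2-{[(4-methoxybenzyl)oxy]methyl}deca-1,5,9-trien-4-ol | C=C(COCc1ccc(OC)cc1)CC(O)/C=C(/CO[Si](c1ccccc1)(c1ccccc1)C(C)(C)C)CCC=C | intermediate
13 | rac-(2E,6E)-3-{[(tert-butyldiphenylsilyl)oxy]methyl}-7-{[(4-methoxybenzyl)oxy]methyl}cycloocta-2,6-dien-1-ol | C1/C=C(COCc2ccc(OC)cc2)\CC(O)/C=C(CO[Si](c2ccccc2)(c2ccccc2)C(C)(C)C)\C1 | intermediate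
14 | (2E,6E)-3-{[(tert-butyldiphenylsilyl)oxy]methyl}-7-{[(4-methoxybenzyl)oxy]methyl}cycloocta-2,6-dien-1-one | C1/C=C(COCc2ccc(OC)cc2)\CC(=O)/C=C(CO[Si](c2ccccc2)(c2ccccc2)C(C)(C)C)\C1 | intermediate
15 | 1-{[(tert-butyldiphenylsilyl)oxy]methyl}-5-{[(4-methoxybenzyl)oxy]methyl}-3-[(trimethylsilyl)oxy]cycloocta-1,3,5-triene (all ring alkenes cis) | C1/C=C(COCc2ccc(OC)cc2)\C=C(O[Si](C)(C)C)/C=C(CO[Si](c2ccccc2)(c2ccccc2)C(C)(C)C)\C1 | intermediate
16 | dichloroacetyl chloride | O=C(Cl)C(Cl)Cl | starting material
17 | dichloroketene (not isolated) | O=C=C(Cl)Cl | intermediate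
18 | rac-(1R*,8R*)-10,10-dichloro-3-{[(tert-butyldiphenylsilyl)oxy]methyl}-7-{[(4-methoxybenzyl)oxy]methyl}-1-[(trimethylsilyl)oxy]bicyclo[6.2.0]deca-2,6-dien-9-one (cis-fused; one enantiomer drawn) | C[Si](C)(C)O[C@]12/C=C(/CO[Si](c3ccccc3)(c3ccccc3)C(C)(C)C)CC/C=C(/COCc3ccc(OC)cc3)[C@H]1C(=O)C2(Cl)Cl | intermediate
19 | rac-(1R*,8R*)-3-{[(tert-butyldiphenylsilyl)oxy]methyl}-7-{[(4-methoxybenzyl)oxy]methyl}-1-[(trimethylsilyl)oxy]bicyclo[6.2.0]deca-2,6-dien-9-one (cis-fused; not isolated) | C[Si](C)(C)O[C@]12/C=C(/CO[Si](c3ccccc3)(c3ccccc3)C(C)(C)C)CC/C=C(/COCc3ccc(OC)cc3)[C@H]1C(=O)C2 | intermediate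
20 | (4E,8E)-5-{[(tert-butyldiphenylsilyl)oxy]methyl}-9-{[(4-methoxybenzyl)oxy]methyl}cyclodeca-4,8-diene-1,3-dione | O=C1CC(=O)/C=C(/CO[Si](c2ccccc2)(c2ccccc2)C(C)(C)C)CC/C=C(/COCc2ccc(OC)cc2)C1 | intermediate
21 | methyl bromoacetate | COC(=O)CBr | starting material
22 | methyl rac-2-[(3E,7E)-4-{[(tert-butyldiphenylsilyl)oxy]methyl}-8-{[(4-methoxybenzyl)oxy]methyl}-2,10-dioxocyclodeca-3,7-dien-1-yl]acetate | COC(=O)CC1C(=O)/C=C(/CO[Si](c2ccccc2)(c2ccccc2)C(C)(C)C)CC/C=C(/COCc2ccc(OC)cc2)CC1=O | intermediate
23 | methyl 2-[(6R,7S)-6-hydroxy-8-oxo-cyclodecadienyl]acetate with C15 OTBDPS and C14 OPMB (germacrane numbering; C6–O trans to C7–C11; not isolated) | COC(=O)C[C@H]1[C@H](O)/C=C(/CO[Si](c2ccccc2)(c2ccccc2)C(C)(C)C)CC/C=C(/COCc2ccc(OC)cc2)CC1=O | intermediate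
24 | (1(10)E,4E,6R,7S)-15-[(tert-butyldiphenylsilyl)oxy]-14-[(4-methoxybenzyl)oxy]-8-oxogermacra-1(10),4-dien-12,6-olide | C1C(=O)O[C@@H]2/C=C(/CO[Si](c3ccccc3)(c3ccccc3)C(C)(C)C)CC/C=C(/COCc3ccc(OC)cc3)CC(=O)[C@@H]12 | intermediate
25 | (1(10)E,4E,6R,7R,8R)-15-[(tert-butyldiphenylsilyl)oxy]-8-hydroxy-14-[(4-methoxybenzyl)oxy]germacra-1(10),4-dien-12,6-olide | C1C(=O)O[C@@H]2/C=C(/CO[Si](c3ccccc3)(c3ccccc3)C(C)(C)C)CC/C=C(/COCc3ccc(OC)cc3)C[C@@H](O)[C@@H]12 | intermediate
26 | (1(10)E,4E,6R,7S,8R)-15-[(tert-butyldiphenylsilyl)oxy]-14-[(4-methoxybenzyl)oxy]-8-[(triethylsilyl)oxy]germacra-1(10),4-dien-12,6-olide | C1C(=O)O[C@@H]2/C=C(/CO[Si](c3ccccc3)(c3ccccc3)C(C)(C)C)CC/C=C(/COCc3ccc(OC)cc3)C[C@@H](O[Si](CC)(CC)CC)[C@@H]12 | intermediate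
27 | 13-(dimethylamino) derivative of 26 (Mannich base; C11 epimers; not isolated) | CN(C)CC1C(=O)O[C@@H]2/C=C(/CO[Si](c3ccccc3)(c3ccccc3)C(C)(C)C)CC/C=C(/COCc3ccc(OC)cc3)C[C@@H](O[Si](CC)(CC)CC)[C@@H]12 | intermediate
28 | 13-(trimethylammonio) derivative of 26 as the iodide (not isolated) | [I-].C[N+](C)(C)CC1C(=O)O[C@@H]2/C=C(/CO[Si](c3ccccc3)(c3ccccc3)C(C)(C)C)CC/C=C(/COCc3ccc(OC)cc3)C[C@@H](O[Si](CC)(CC)CC)[C@@H]12 | intermediate
29 | (1(10)E,4E,6R,7S,8R)-15-[(tert-butyldiphenylsilyl)oxy]-14-[(4-methoxybenzyl)oxy]-8-[(triethylsilyl)oxy]germacra-1(10),4,11(13)-trien-12,6-olide | C=C1C(=O)O[C@@H]2/C=C(/CO[Si](c3ccccc3)(c3ccccc3)C(C)(C)C)CC/C=C(/COCc3ccc(OC)cc3)C[C@@H](O[Si](CC)(CC)CC)[C@@H]12 | intermediate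
30 | (1(10)E,4E,6R,7R,8R)-8,15-dihydroxy-14-[(4-methoxybenzyl)oxy]germacra-1(10),4,11(13)-trien-12,6-olide | C=C1C(=O)O[C@@H]2/C=C(/CO)CC/C=C(/COCc3ccc(OC)cc3)C[C@@H](O)[C@@H]12 | intermediate
31 | (1(10)E,4E,6R,7R,8R)-15-acetoxy-8-hydroxy-14-[(4-methoxybenzyl)oxy]germacra-1(10),4,11(13)-trien-12,6-olide | C=C1C(=O)O[C@@H]2/C=C(/COC(C)=O)CC/C=C(/COCc3ccc(OC)cc3)C[C@@H](O)[C@@H]12 | intermediate
32 | (S)-2-methylbutanoic acid | OC(=O)[C@@H](C)CC | starting material
33 | (1(10)E,4E,6R,7R,8R)-15-acetoxy-14-[(4-methoxybenzyl)oxy]-8-{[(2S)-2-methylbutanoyl]oxy}germacra-1(10),4,11(13)-trien-12,6-olide | C=C1C(=O)O[C@@H]2/C=C(/COC(C)=O)CC/C=C(/COCc3ccc(OC)cc3)C[C@@H](OC(=O)[C@@H](C)CC)[C@@H]12 | intermediate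
34 | (1(10)E,4E,6R,7R,8R)-15-acetoxy-14-hydroxy-8-{[(2S)-2-methylbutanoyl]oxy}germacra-1(10),4,11(13)-trien-12,6-olide | C=C1C(=O)O[C@@H]2/C=C(/COC(C)=O)CC/C=C(/CO)C[C@@H](OC(=O)[C@@H](C)CC)[C@@H]12 | intermediate
35 | (1(10)E,4E,6R,7R,8R)-15-acetoxy-8-{[(2S)-2-methylbutanoyl]oxy}-14-oxogermacra-1(10),4,11(13)-trien-12,6-olide (CNP0230988.9) | C=C1C(=O)O[C@@H]2/C=C(/COC(C)=O)CC/C=C(/C=O)C[C@@H](OC(=O)[C@@H](C)CC)[C@@H]12 | target

## Step count and least certain steps

Total: 22 steps. Longest linear sequence: 20 steps (steps 1–4 and 7–22; steps 5 and 6 prepare bromide 10).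

**Step 11 (key step).** The most likely failure is loss of site selectivity: attack of the ketene at the vinylogous terminus C1, leading to addition across C1=C10 or to a six-membered adduct. Hydrolysis or electrocyclisation of the trienol ether, or simple C-acylation after loss of the silyl group, are further ways to fail. The fallback makes the cycloaddition intramolecular, so that a tether and not the electronic bias chooses the site. It sets out from 14 and returns at 22, bypassing steps 12 and 13. The lithium enolate of 14 is O-acylated with succinic anhydride to the enol hemisuccinate F1. 1-Chloro-N,N,2-trimethylprop-1-en-1-amine converts it under neutral conditions into the acid chloride F2. Et3N in warm toluene releases the tethered ketene F3, which can only reach C6=C9 (three atoms between the ketene carbon and C6) and closes the cyclobutanone and the lactone ring together to give the tricyclic lactone F4. K2CO3 in MeOH opens the lactone to the C6 alkoxide, and retro-aldol cleavage of C6–C9 delivers 22. This is an intramolecular ketene–alkene cycloaddition of a known type applied to an enol ester; its own weak point is the unfavourable ester conformation needed for closure.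

**Step 14.** Three things can go wrong: reduction of the C8 carbonyl or of the C4=C5 bond, incomplete epimerisation at C7, or diastereoselection for the hydroxy ketone with C6–O cis to C7–C11. The last cannot give the trans lactone by acyl substitution. The fallback uses the cis outcome and inverts C6 in the ring closure. It sets out from 20 and returns at 24. Alkylation of 20 with allyl bromoacetate gives the allyl ester F5. Transfer hydrogenation with the (R,R)-enantiomer of the catalyst gives the (6S,7S)-hydroxy ketone F6. Pd(PPh3)4 with morpholine removes the allyl group under neutral conditions to give the hydroxy acid F7. Mitsunobu lactonisation (PPh3, DIAD) displaces the activated C6 oxygen by the carboxylate with inversion and gives 24.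

**Step 15.** The ten-membered ring may expose the other face of the C8 carbonyl, giving poor facial selectivity, and the C8 alkoxide may translactonise onto C12. The fallback corrects the configuration by substitution instead of reduction. It sets out from 24 and returns at 25. If the reduction gives the C8 epimer F8, a Mitsunobu reaction with chloroacetic acid (PPh3, DIAD) gives the inverted chloroacetate F9. Thiourea with NaHCO3 in EtOH then removes the chloroacetyl group without touching the lactone and gives 25.

**Step 13.** O-alkylation or double alkylation of the β-diketone may compete. The fallback is a reductive alkylation in place of the enolate alkylation. It sets out from 20 and returns at 22. Proline-catalysed condensation of 20 with methyl glyoxylate gives the alkylidene dione F10, which is reduced in the same flask by Hantzsch ester through conjugate hydride transfer to 22. Only C–C bond formation is possible and the product cannot react a second time.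

## Further compounds

F1 | step 11 | enol hemisuccinate of 14 (4-oxo-4-[(cyclooctatrienyl)oxy]butanoic acid; O-acyl at C6) | C1/C=C(COCc2ccc(OC)cc2)\C=C(OC(=O)CCC(=O)O)/C=C(CO[Si](c2ccccc2)(c2ccccc2)C(C)(C)C)\C1
F2 | step 11 | acid chloride of F1 | C1/C=C(COCc2ccc(OC)cc2)\C=C(OC(=O)CCC(=O)Cl)/C=C(CO[Si](c2ccccc2)(c2ccccc2)C(C)(C)C)\C1
F3 | step 11 | tethered ketene from F2 (not isolated) | C1/C=C(COCc2ccc(OC)cc2)\C=C(OC(=O)CC=C=O)/C=C(CO[Si](c2ccccc2)(c2ccccc2)C(C)(C)C)\C1
F4 | step 11 | racemic tricyclic lactone (cyclobutanone cis-fused to the eight-membered ring and to the γ-lactone; one enantiomer drawn) | O=C1O[C@]23/C=C(/CO[Si](c4ccccc4)(c4ccccc4)C(C)(C)C)CC/C=C(/COCc4ccc(OC)cc4)[C@H]2C(=O)[C@@H]3C1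
F5 | step 14 | allyl ester analogue of 22 (racemic) | C=CCOC(=O)CC1C(=O)/C=C(/CO[Si](c2ccccc2)(c2ccccc2)C(C)(C)C)CC/C=C(/COCc2ccc(OC)cc2)CC1=O
F6 | step 14 | allyl (6S,7S)-6-hydroxy-8-oxo ester (C6–O cis to C7–C11) | C=CCOC(=O)C[C@H]1[C@@H](O)/C=C(/CO[Si](c2ccccc2)(c2ccccc2)C(C)(C)C)CC/C=C(/COCc2ccc(OC)cc2)CC1=O
F7 | step 14 | (6S,7S)-6-hydroxy-8-oxo acid | OC(=O)C[C@H]1[C@@H](O)/C=C(/CO[Si](c2ccccc2)(c2ccccc2)C(C)(C)C)CC/C=C(/COCc2ccc(OC)cc2)CC1=O
F8 | step 15 | C8 epimer of 25 (6R,7R,8S) | C1C(=O)O[C@@H]2/C=C(/CO[Si](c3ccccc3)(c3ccccc3)C(C)(C)C)CC/C=C(/COCc3ccc(OC)cc3)C[C@H](O)[C@@H]12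
F9 | step 15 | 8-O-chloroacetate of 25 (6R,7R,8R) | C1C(=O)O[C@@H]2/C=C(/CO[Si](c3ccccc3)(c3ccccc3)C(C)(C)C)CC/C=C(/COCc3ccc(OC)cc3)C[C@@H](OC(=O)CCl)[C@@H]12
F10 | step 13 | alkylidene dione from 20 and methyl glyoxylate (exocyclic C7=C11; alkene isomers; not isolated) | COC(=O)C=C1C(=O)/C=C(/CO[Si](c2ccccc2)(c2ccccc2)C(C)(C)C)CC/C=C(/COCc2ccc(OC)cc2)CC1=O
A1 | alternative 1 | open-chain C6 aldehyde with the C5 vinyl iodide (iodine cis to C3) and both esters in place | I/C=C(/COC(C)=O)CC/C=C(/COCc1ccc(OC)cc1)C[C@@H](OC(=O)[C@@H](C)CC)[C@H](C=O)C(=C)COCc1ccc(OC)cc1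
A2 | alternative 1 | ten-membered C6 alcohol with both esters installed | C=C(COCc1ccc(OC)cc1)[C@H]1[C@H](O)/C=C(/COC(C)=O)CC/C=C(/COCc2ccc(OC)cc2)C[C@H]1OC(=O)[C@@H](C)CC
A3 | alternative 2 | cis-fused bicyclo[5.3.0]decenol with C6 tertiary hydroxyl and C1 mesylate trans to C14 | O[C@@]12C=C(CO[Si](c3ccccc3)(c3ccccc3)C(C)(C)C)CC[C@H](OS(C)(=O)=O)[C@]1(COCc3ccc(OC)cc3)C[C@@H](O[Si](C)(C)C(C)(C)C)[C@H]2CC(=O)OC(C)(C)C
A4 | alternative 2 | ten-membered 1(10),4-dien-6-one with C8 silyl ether and C7 acetate arm | O=C1/C=C(/CO[Si](c2ccccc2)(c2ccccc2)C(C)(C)C)CC/C=C(/COCc2ccc(OC)cc2)C[C@@H](O[Si](C)(C)C(C)(C)C)[C@H]1CC(=O)OC(C)(C)C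
A5 | alternative 3 | cyclohexenone (ring C5–C10) with C8 silyl ether and C7 acetate arm | O=C1C=C(COCc2ccc(OC)cc2)C[C@@H](O[Si](C)(C)C(C)(C)C)[C@H]1CC(=O)OC(C)(C)C
A6 | alternative 3 | methyl cyclobut-1-ene-1-carboxylate | COC(=O)C1=CCC1
A7 | alternative 3 | head-to-head cis-anti-cis photoadduct (tricyclo[4.4.0.0(2,5)]decanone) | O=C1[C@@H]2[C@@]3(C(=O)OC)CC[C@H]3[C@]2(COCc4ccc(OC)cc4)C[C@@H](O[Si](C)(C)C(C)(C)C)[C@H]1CC(=O)OC(C)(C)C
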